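**Plan**

- Cuts: (i) a retro-[4+2] through ring A, which breaks the bond from the quaternary carbon to the neighbouring ring sp2 carbon together with the ring CH2–CH2 bond and so opens ring A and the seven-membered enol lactone at once; (ii) a retro-[3,3] of the resulting allenyl ester to a tertiary propargylic ester; (iii) the ester C–O bond; (iv) the thiazine C–N and C–S bonds (hypotaurine).
- Enabling feature: ring A carries the endocyclic C(CH3)=CH and the exocyclic enol-ester C=CH–O double bonds on neighbouring carbons, and the quaternary carbon joins this diene to the arene carbon ortho to the lactone carbonyl. Ring A plus the oxepinone is therefore the Diels–Alder adduct of a 1-acyloxy vinylallene with an ortho-isopropenyl group held by the ester.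
- Forward order: the tetralone acid is iodinated, given its isopropenyl group and oxygenated to a masked 2-methoxy-1,4-naphthoquinone; it is esterified with (R)-3-methylpent-1-en-4-yn-3-ol; the quinone and the thiazine dioxide are then made; ring A and the oxepinone close together in the last step.
- Stereochemistry: the carbinol centre of (S)-2-methylglycidol becomes the R centre of the propargylic ester, then the Ra allene axis, then the S quaternary carbon (centre-to-axis-to-centre transfer; the carbinol centre itself ends as an sp2 carbon).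

Key step: step 10

Remark: compounds 1, 5, 7 and 16 are taken as purchasable; the position of the tetralone carbonyl of 5 fixes which quinone carbon later carries nitrogen.

**Step 1**
Reactants: 1 (S)-2-methylglycidol
Product: 3 (S)-2-ethynyl-2-methyloxirane, via (R)-2-methyloxirane-2-carbaldehyde 2 (not isolated)
Conditions: Dess–Martin periodinane, pyridine, CH2Cl2, 0 to 23 °C; aqueous wash, dried solution used directly; then dimethyl (1-diazo-2-oxopropyl)phosphonate, K2CO3, MeOH, 0 to 23 °C; product kept as a distilled ether solution
Reagents that add atoms: dimethyl (1-diazo-2-oxopropyl)phosphonate COP(=O)(OC)C(=[N+]=[N-])C(C)=O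
Why: Dess–Martin oxidation followed by Seyferth–Gilbert homologation with the Ohira–Bestmann reagent should give the alkyne without touching any bond at the stereocentre, which has no α-hydrogen.

**Step 2**
Reactants: 3 (S)-2-ethynyl-2-methyloxirane
Product: 4 (R)-3-methylpent-1-en-4-yn-3-ol
Conditions: Me3S+ I− (3 equiv), n-BuLi (2.9 equiv), THF, −10 to 23 °C; H2O
Reagents that add atoms: trimethylsulfonium iodide C[S+](C)C.[I-]
Why: Dimethylsulfonium methylide should open the epoxide at its CH2 carbon and the β-alkoxy sulfonium salt should lose Me2S on deprotonation (one-carbon epoxide-to-allylic-alcohol homologation), so the C–O bond at the stereocentre stays intact and the descriptor changes from S to R only through the priority change.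

**Step 3**
Reactants: 5 5-oxo-5,6,7,8-tetrahydronaphthalene-2-carboxylic acid
Product: 6 3-iodo-5-oxo-5,6,7,8-tetrahydronaphthalene-2-carboxylic acid
Conditions: [Cp*Ir(H2O)3]SO4 (3 mol %; Cp* = C5Me5), N-iodosuccinimide (1.2 equiv), (CF3)2CHOH, 40 °C
Reagents that add atoms: N-iodosuccinimide O=C1CCC(=O)N1I
Why: Carboxylate-directed ortho C–H iodination by the trivalent iridium catalyst should occur at C3 only, because the other ortho position (C1) is flanked by the ring CH2 and the acyl-substituted ring is too electron-poor for undirected iodination.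

**Step 4**
Reactants: 6 3-iodo-5-oxo-5,6,7,8-tetrahydronaphthalene-2-carboxylic acid; 7 isopropenylboronic acid pinacol ester
Product: 8 5-oxo-3-(prop-1-en-2-yl)-5,6,7,8-tetrahydronaphthalene-2-carboxylic acid
Conditions: PdCl2(dppf) (5 mol %), K2CO3 (3.5 equiv), 1,4-dioxane/H2O 4:1, 85 °C; cold dilute HCl to pH 4
Reagents that add atoms: none
Why: Suzuki–Miyaura coupling of an aryl iodide runs on the free carboxylate, and the cold, weakly acidic work-up should keep the 2-isopropenylbenzoic acid from closing to the dimethylphthalide.

**Step 5**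
Reactants: 8 5-oxo-3-(prop-1-en-2-yl)-5,6,7,8-tetrahydronaphthalene-2-carboxylic acid
Product: 9 6-hydroxy-5,8-dioxo-3-(prop-1-en-2-yl)-5,8-dihydronaphthalene-2-carboxylic acid
Conditions: t-BuOK (5 equiv), O2 (1 atm), t-BuOH, 25 °C; cold 1 M HCl to pH 3
Reagents that add atoms: dioxygen O=O
Why: Base-mediated autoxidation of a 1-tetralone oxygenates the enolate α-carbon and then the benzylic CH2, which should give the 2-hydroxy-1,4-naphthoquinone with the hydroxyl fixed on the carbon next to the former ketone.

**Step 6**
Reactants: 9 6-hydroxy-5,8-dioxo-3-(prop-1-en-2-yl)-5,8-dihydronaphthalene-2-carboxylic acid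
Product: 12 5,6,8-trimethoxy-3-(prop-1-en-2-yl)naphthalene-2-carboxylic acid, via 5,6,8-trihydroxy-3-(prop-1-en-2-yl)naphthalene-2-carboxylic acid 10 (not isolated), via methyl 5,6,8-trimethoxy-3-(prop-1-en-2-yl)naphthalene-2-carboxylate 11 (not isolated)
Conditions: Na2S2O4, THF/H2O, 23 °C, N2; then Me2SO4 (6 equiv), aqueous KOH, Bu4NBr (cat.), 23 °C; then KOH, MeOH/H2O, 60 °C; cold 1 M HCl to pH 3
Reagents that add atoms: dimethyl sulfate COS(=O)(=O)OC; potassium hydroxide [K+].[OH-]
Why: Reductive methylation of a hydroxynaphthoquinone (dithionite reduction, then phase-transfer Williamson O-methylation) followed by saponification of the methyl ester formed alongside should leave the quinone masked as three methyl ethers for the esterification.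

**Step 7**
Reactants: 12 5,6,8-trimethoxy-3-(prop-1-en-2-yl)naphthalene-2-carboxylic acid; 4 (R)-3-methylpent-1-en-4-yn-3-ol
Product: 14 (3R)-3-methylpent-1-en-4-yn-3-yl 5,6,8-trimethoxy-3-(prop-1-en-2-yl)naphthalene-2-carboxylate, via 5,6,8-trimethoxy-3-(prop-1-en-2-yl)naphthalene-2-carbonyl chloride 13 (not isolated)
Conditions: 1-chloro-N,N,2-trimethylprop-1-en-1-amine, CH2Cl2, 0 to 23 °C; then 4, Et3N, DMAP (0.2 equiv), CH2Cl2, 23 to 40 °C
Reagents that add atoms: none
Why: The acid chloride forms without free HCl, so the isopropenyl group is spared, and DMAP-catalysed acylation of the tertiary propargylic alcohol leaves the carbinol C–O bond intact, so 14 keeps the R configuration.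

**Step 8**
Reactants: 14 (3R)-3-methylpent-1-en-4-yn-3-yl 5,6,8-trimethoxy-3-(prop-1-en-2-yl)naphthalene-2-carboxylate
Product: 15 (3R)-3-methylpent-1-en-4-yn-3-yl 6-methoxy-5,8-dioxo-3-(prop-1-en-2-yl)-5,8-dihydronaphthalene-2-carboxylate
Conditions: (NH4)2Ce(NO3)6 (2.5 equiv), MeCN/H2O 2:1, 0 °C, 15 min
Reagents that add atoms: water O
Why: Oxidative demethylation of a 1,2,4-trimethoxyarene by tetravalent cerium should give the para-quinone from the two 1,4-related ethers and keep the third methoxy group as a vinylogous ester, while the short time at 0 °C spares the tertiary ester and the alkenes.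

**Step 9**
Reactants: 15 (3R)-3-methylpent-1-en-4-yn-3-yl 6-methoxy-5,8-dioxo-3-(prop-1-en-2-yl)-5,8-dihydronaphthalene-2-carboxylate; 16 hypotaurine
Product: 17 (3R)-3-methylpent-1-en-4-yn-3-yl 5,10-dioxo-7-(prop-1-en-2-yl)-3,4,5,10-tetrahydro-2H-naphtho[2,3-b][1,4]thiazine-8-carboxylate 1,1-dioxide
Conditions: hypotaurine (1.5 equiv), MeCN/EtOH/H2O 1:1:1, air, 23 °C
Reagents that add atoms: none
Why: In this hypotaurine annulation of a quinone the amine displaces methoxide at the vinylogous ester carbon (addition–elimination) and the sulfinate sulfur adds to the neighbouring CH with reoxidation by air, so in either order nitrogen should end on the former methoxy carbon and sulfur on the CH carbon, giving one regioisomer of the 1,1-dioxothiazine.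

**Step 10**
Reactants: 17 (3R)-3-methylpent-1-en-4-yn-3-yl 5,10-dioxo-7-(prop-1-en-2-yl)-3,4,5,10-tetrahydro-2H-naphtho[2,3-b][1,4]thiazine-8-carboxylate 1,1-dioxide
Product: 19 target CNP0348176.1, via (Ra)-allenyl ester 18 (not isolated)
Conditions: AgSbF6 (5 mol %), ClCH2CH2Cl, 0 to 23 °C; then Et3N (10 mol %), toluene (to 0.005 M), 90 °C
Reagents that add atoms: none
Why: Monovalent silver activates the alkyne, the ester carbonyl oxygen attacks the terminal alkyne carbon (6-endo) and the dioxinium intermediate fragments, a Saucy–Marbet-type suprafacial [3,3] acyloxy shift that turns the R carbinol centre into the Ra axis of 18 and is favoured over the 1,2-shift by the tertiary, vinyl-substituted centre and by silver in place of gold. The 1-acyloxy vinylallene 18 then undergoes a type 1 intramolecular Diels–Alder reaction with the isopropenyl group (closest known class: propargyl ester or propargyl vinyl ether rearrangement followed by vinylallene cycloaddition), forming the bond from the quaternary carbon to the ring sp2 carbon and the CH2–CH2 bond. Ring A closes in the [4+2] mode (4π from the allene C=C remote from oxygen plus the vinyl group, 2π from the isopropenyl group) and the seven-membered enol lactone closes at the same time in the fused mode through the five-atom ester–arene tether, the bridged alternative needing an eight-membered ring. The new quaternary stereocentre is controlled by the allene axis: the dienophile can reach only the diene face on which the acyloxy oxygen stands (the lactone requires the Z enol ester) and the arene must lie over the allene terminus, exo to the diene, so a single approach remains and it should give the S configuration. The step needs 1,3- over 1,2-acyloxy migration, no racemisation of 18 (the silver salt is quenched with Et3N before heating) and intra- over intermolecular cycloaddition (high dilution; the fully substituted quinone C=C does not compete).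

**Compound list**

1 | (S)-2-methylglycidol, [(2S)-2-methyloxiran-2-yl]methanol | C[C@]1(CO)CO1 | starting material
2 | (R)-2-methyloxirane-2-carbaldehyde (not isolated) | C[C@]1(C=O)CO1 | intermediate
3 | (S)-2-ethynyl-2-methyloxirane | C[C@]1(C#C)CO1 | intermediate
4 | (R)-3-methylpent-1-en-4-yn-3-ol | C[C@](O)(C#C)C=C | intermediate
5 | 5-oxo-5,6,7,8-tetrahydronaphthalene-2-carboxylic acid | O=C1CCCc2cc(C(=O)O)ccc21 | starting material
6 | 3-iodo-5-oxo-5,6,7,8-tetrahydronaphthalene-2-carboxylic acid | O=C1CCCc2cc(C(=O)O)c(I)cc21 | intermediate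
7 | isopropenylboronic acid pinacol ester | CC(=C)B1OC(C)(C)C(C)(C)O1 | starting material
8 | 5-oxo-3-(prop-1-en-2-yl)-5,6,7,8-tetrahydronaphthalene-2-carboxylic acid | CC(=C)c1cc2C(=O)CCCc2cc1C(=O)O | intermediate
9 | 6-hydroxy-5,8-dioxo-3-(prop-1-en-2-yl)-5,8-dihydronaphthalene-2-carboxylic acid | CC(=C)c1cc2C(=O)C(O)=CC(=O)c2cc1C(=O)O | intermediate
10 | 5,6,8-trihydroxy-3-(prop-1-en-2-yl)naphthalene-2-carboxylic acid (not isolated) | CC(=C)c1cc2c(O)c(O)cc(O)c2cc1C(=O)O | intermediate
11 | methyl 5,6,8-trimethoxy-3-(prop-1-en-2-yl)naphthalene-2-carboxylate (not isolated) | CC(=C)c1cc2c(OC)c(OC)cc(OC)c2cc1C(=O)OC | intermediate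
12 | 5,6,8-trimethoxy-3-(prop-1-en-2-yl)naphthalene-2-carboxylic acid | CC(=C)c1cc2c(OC)c(OC)cc(OC)c2cc1C(=O)O | intermediate
13 | 5,6,8-trimethoxy-3-(prop-1-en-2-yl)naphthalene-2-carbonyl chloride (not isolated) | CC(=C)c1cc2c(OC)c(OC)cc(OC)c2cc1C(Cl)=O | intermediate
14 | (3R)-3-methylpent-1-en-4-yn-3-yl 5,6,8-trimethoxy-3-(prop-1-en-2-yl)naphthalene-2-carboxylate | C=C[C@@](C)(OC(=O)c1cc2c(OC)cc(OC)c(OC)c2cc1C(C)=C)C#C | intermediate
15 | (3R)-3-methylpent-1-en-4-yn-3-yl 6-methoxy-5,8-dioxo-3-(prop-1-en-2-yl)-5,8-dihydronaphthalene-2-carboxylate | C=C[C@@](C)(OC(=O)c1cc2C(=O)C=C(OC)C(=O)c2cc1C(C)=C)C#C | intermediate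
16 | hypotaurine (2-aminoethanesulfinic acid) | NCCS(=O)O | starting material
17 | (3R)-3-methylpent-1-en-4-yn-3-yl 5,10-dioxo-7-(prop-1-en-2-yl)-3,4,5,10-tetrahydro-2H-naphtho[2,3-b][1,4]thiazine-8-carboxylate 1,1-dioxide | C=C[C@@](C)(OC(=O)c1cc2C(=O)C3=C(NCCS3(=O)=O)C(=O)c2cc1C(C)=C)C#C | intermediate
18 | (Ra)-3-methylpenta-1,2,4-trien-1-yl ester of the acid of 17 (acyloxy allene, not isolated) | [H]C(OC(=O)c1cc2C(=O)C3=C(NCCS3(=O)=O)C(=O)c2cc1C(C)=C)=[C@@]=C(C)C=C | intermediate
19 | target CNP0348176.1: enol lactone (2-benzoxepin-1-one ring) whose =CH–O carbon is exocyclic on the 2-methylcyclohex-2-ene ring A; the (S)-quaternary C(CH3) joins ring A to C7 of 3,4-dihydro-2H-naphtho[2,3-b][1,4]thiazine-5,10-dione 1,1-dioxide and the lactone carbonyl sits on C8 | CC1=CCC[C@]2(C)C1=COC(=O)c1cc3c(cc12)C(=O)C1=C(C3=O)S(=O)(=O)CCN1 | target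

**Step count**

Total: 10 steps. Longest linear sequence: 8 steps (5 to 19, steps 3 to 10).

**Steps most likely to fail**

1. Step 10. The axial configuration may be lost before the cycloaddition (silver-mediated ionisation of the allenyl ester), the ester may divert into a 1,2-acyloxy shift, or the reaction may stall because the sulfonyl enaminone quinone ties up the silver salt or limits solubility. Fallback: the ring-forming cascade is moved ahead of quinone and thiazine construction, onto the electron-rich, non-coordinating ester 14. Treatment of 14 with AgBF4 (5 mol %) in chlorobenzene at 23 °C should give (Ra)-3-methylpenta-1,2,4-trien-1-yl 5,6,8-trimethoxy-3-(prop-1-en-2-yl)naphthalene-2-carboxylate F1 (not isolated), which on dilution and heating at 90 °C should close to the (S)-trimethoxynaphthalene-fused enol lactone F2. Oxidative demethylation of F2 with (NH4)2Ce(NO3)6 in MeCN/H2O at 0 °C should give the (S)-methoxyquinone enol lactone F3, and hypotaurine annulation of F3 under the conditions of step 9 comes back to the route at 19.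

2. Step 9. Ring closure by the sulfinate and reoxidation may be slow, and substitution of methoxide by the sulfinate instead of the amine would erode the regiocontrol. Fallback: sulfur is brought in at the sulfide level and oxidised afterwards. From 15, 2-aminoethanethiol in EtOH under air at 23 °C should add through sulfur at the quinone CH carbon, reoxidise, and close by intramolecular displacement of methoxide by the amine to give the dihydrothiazinoquinone (sulfide) ester F4. Oxidation of the sulfide with H2O2 and Na2WO4 (cat.) in MeOH then comes back to the route at 17.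

3. Step 8. The acidic cerium medium may ionise the tertiary propargylic–allylic ester, the isopropenyl group may be oxidised, or some ortho-quinone may form. Fallback: the quinone is unmasked before the ester is made. From 12, (NH4)2Ce(NO3)6 in MeCN/H2O at 0 °C should give 6-methoxy-5,8-dioxo-3-(prop-1-en-2-yl)-5,8-dihydronaphthalene-2-carboxylic acid F5. With 1-chloro-N,N,2-trimethylprop-1-en-1-amine this is converted into 6-methoxy-5,8-dioxo-3-(prop-1-en-2-yl)-5,8-dihydronaphthalene-2-carbonyl chloride F6, which is acylated onto 4 (Et3N, DMAP cat., CH2Cl2) and comes back to the route at 15.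

**Further compounds**

F1 | step 10 | (Ra)-3-methylpenta-1,2,4-trien-1-yl 5,6,8-trimethoxy-3-(prop-1-en-2-yl)naphthalene-2-carboxylate | [H]C(OC(=O)c1cc2c(OC)cc(OC)c(OC)c2cc1C(C)=C)=[C@@]=C(C)C=C
F2 | step 10 | (S)-trimethoxynaphthalene-fused enol lactone (ring A and oxepinone of 19 on a 5,6,8-trimethoxynaphthalene) | CC1=CCC[C@]2(C)C1=COC(=O)c1cc3c(OC)cc(OC)c(OC)c3cc12
F3 | step 10 | (S)-2-methoxy-1,4-naphthoquinone-fused enol lactone | CC1=CCC[C@]2(C)C1=COC(=O)c1cc3C(=O)C=C(OC)C(=O)c3cc12
F4 | step 9 | (3R)-3-methylpent-1-en-4-yn-3-yl 5,10-dioxo-7-(prop-1-en-2-yl)-3,4,5,10-tetrahydro-2H-naphtho[2,3-b][1,4]thiazine-8-carboxylate | C=C[C@@](C)(OC(=O)c1cc2C(=O)C3=C(NCCS3)C(=O)c2cc1C(C)=C)C#C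
F5 | step 8 | 6-methoxy-5,8-dioxo-3-(prop-1-en-2-yl)-5,8-dihydronaphthalene-2-carboxylic acid | CC(=C)c1cc2C(=O)C(OC)=CC(=O)c2cc1C(=O)O
F6 | step 8 | 6-methoxy-5,8-dioxo-3-(prop-1-en-2-yl)-5,8-dihydronaphthalene-2-carbonyl chloride | CC(=C)c1cc2C(=O)C(OC)=CC(=O)c2cc1C(Cl)=O
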